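## Structural features

The target is a flavan-3-ol of the (−)-epicatechin type: rings A and C form a chroman, ring B is a catechol on C2, and C8 is tied through one methylene carbon to ring D, a fully substituted acylphloroglucinol. Going round ring D, the substituents are the (S)-2-methylbutanoyl group, a methyl ether, a C-methyl group, a hydroxyl, the bridge carbon and a second hydroxyl. The bridge therefore sits between two free phenols, with the ether oxygen para to it. C2 and C3 are adjacent stereocentres with the aryl group and the hydroxyl cis (2R,3R); the third stereocentre, the α-carbon of the acyl chain, is remote and enolisable. The six free phenols are easily oxidised, the benzylic C2–O1 bond can open under acid or base with loss of the C2 configuration, and rings A and D react with electrophiles under mild conditions. The real difficulties are the cis relation at C2/C3, placing the bridge on C8 and not on the electronically similar C6, and the position of the single O-methyl group on ring D. The key step uses the fact that ring A carries O1 on C8a and the bridge carbon on the neighbouring C8: this is the pattern left when an oxygen nucleophile and a carbon electrophile add across an aryne spanning C8–C8a.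

## Logic of the disconnections

**33 to 32.** The five oxygen–benzyl bonds on rings A and B and on the C3 oxygen are cut last. Free catechol and phloroglucinol units cannot be carried through base, acid or oxidants, and benzyl ethers come off under neutral hydrogenolysis that does not touch C2. The demand on the forward step is that the aryl ketone and the benzylic C2–O1 bond are not reduced.

**32 to 23 and 30.** The bond between the bridge carbon and ring D is cut. The carbon of 30 that receives the bridge is its only unsubstituted ring position and lies between two free hydroxyls, so 30 is a one-site carbon nucleophile. The bridge carbon of 23 ionises easily to 31 because three ring-A oxygens stabilise the cation. This splits the molecule into two halves of similar size and keeps ring D away from all strongly basic steps. The forward step needs an acid weak enough to leave ring C closed and enough 30 to outrun attack by C6 of a second molecule of 23.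

**23 to 22.** This is only a change of oxidation level at the bridge carbon; 22 is what a formylation delivers.

**22 to 17 (key step).** The bonds O1–C8a and C8–C(formyl) are cut. Both lie on adjacent carbons of ring A, so they can be traced to an aryne across C8–C8a that takes up the side-chain alkoxide at one end and a formyl cation equivalent at the other. Ring C and the bridge carbon then come from one open-chain bromoarene, the C8/C6 question is decided by where the bromine sits, and both stereocentres are already in place and are not touched. The forward step requires metalation next to bromine, the carbinol oxygen as the only tethered nucleophile (hence the ether on the neighbouring oxygen), and an aryllithium that survives until the quench.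

**17 to 14 and 16 (from 15).** The carbon–carbon bond between the carbinol carbon (future C2) and ring B is cut. The α-benzyloxy group of 14 can hold magnesium in a five-membered chelate and so direct the incoming aryl group to the threo product. Ring B then arrives as a commercial bromide. The forward step needs chelation to dominate and 14 to be used before it can epimerise.

**14 to 13 to 12 to 10 and 6.** After two oxidation-level changes, the bond between the ether carbon (future C3) and the benzylic carbon (future C4) is cut. A glycolate enolate on a chiral auxiliary sets this centre with a reliable facial bias and brings the C3 oxygen in already as the benzyl ether the key step requires. The demand is a clean alkylation with the hindered, electron-rich electrophile 6, which has to be made fresh.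

**6 to 5 to 4 to 2 to 1, and 10 to 7 and 8.** The benzylic bromide is traced through the alcohol and the aldehyde to a formylation of 2, whose substitution pattern directs the new carbon next to bromine; 2 comes from 1 by etherification. 10 is an N-acylation of 7 with 8.

**30 to 29 to 28 to 27 to 24 and 25 (through 26).** The methyl ether is cut back to a phenol that is the last one left after two benzylations, and the acyl bond is cut to a Friedel–Crafts pair. The two open carbons of 25 are equivalent, so acylation has one outcome; the only selectivity required is between the two hydroxyls ortho to the ketone in 27.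

## Other disconnections considered

**Alternative 1:** The cut is C4–C4a of ring C. In the forward step the aryl ether A1 would be treated with BF3·OEt2. In A1 the ring-A phenol, already carrying ring D on C8, is bound to the benzylic carbon of an (R,R)-configured aryl glycidyl unit. C4a would attack the terminal epoxide carbon and give the flavan-3-ol A2.
- In its favour: C8 is blocked before ring C forms, so the arene can only close at C4a. Both stereocentres are made beforehand by catalytic asymmetric oxidation and are not touched by the closure. The C3 hydroxyl appears free and distinct from every phenol. Ring D can be present because nothing basic is used.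
- Where it is equal or better: on the free C3 hydroxyl and on tolerance of ring D it is the better plan; on the origin of the stereocentres (a catalyst, no auxiliary) it is at least equal.
- Against it: closure at the primary carbon (6-endo) competes with attack at the internal carbon (5-exo). The Lewis acid can ionise the benzylic C2–O bond, which is why ring B has to be made electron-poor as a bis-pivalate. That adds a second kind of protecting group, whose removal needs base or hydride in the presence of the ketone and the base-sensitive C2. Making A1 requires etherifying a hindered phenol at a secondary benzylic carbon with clean inversion. The bridge must be placed on the ring-A phenol first, where the position between the two benzyloxy groups competes.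
- Comparison: structurally it forms a carbon–carbon bond of ring C where the chosen plan forms a carbon–oxygen bond. Mechanistically it biases a cationic epoxide opening, whereas the chosen plan fixes regiochemistry by the position of a bromine atom. In step count the two should be close, with one extra deprotection for Alternative 1 and more regiochemical branch points.

**Alternative 2:** The cut removes two bonds of ring D. Heating cyclobutenone A3 with siloxyalkyne A4 (carried on the C8 methylene of the protected flavan) would give phenol A5. The sequence is a four-electron ring opening, a [2+2] addition, a second ring opening and a six-electron closure.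
- In its favour: the oxygen pattern of ring D is fixed without any selective O-alkylation. The new hydroxyl and the silyloxy group flank the bridge, and the methoxy group lies next to the C-methyl group. The conditions are neutral and leave the flavan stereocentres alone.
- Where it is equal or better: on fixing the ring-D oxygen pattern it is the better plan, since step 13 of the chosen route depends on a selectivity.
- Against it: A5 lacks the acyl group. It would have to go in late, between the silyloxy and methoxy groups, by Friedel–Crafts or Fries chemistry. The substrate then carries five benzyl ethers, an acid-labile ring C and a nucleophilic C6, and the acyl donor is enantiopure and α-branched. A4 already needs a C8-selective functionalisation of the flavan, so this cut leaves the C8/C6 problem to other chemistry. Siloxyalkynes are sensitive to hydrolysis.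
- Comparison: structurally it builds ring D atom by atom where the chosen plan buys ring D's carbons. Mechanistically the pericyclic cascade is regiochemically cleaner than electrophilic substitution. In step economy it is clearly longer and carries the most valuable material through more steps.

**Alternative 3:** The cut removes C3–C4 and O1–C2. Salicyl alcohol A6 would be dehydrated to quinone methide A7, which would add to the Z enol acetate A8 in a [4+2] reaction and give the C3 acetate A9.
- In its favour: ring C and both stereocentres form in one step from two fragments of similar size. The cis relation follows from the Z geometry of A8. The bridge is fixed on ring A beforehand because both positions ortho to the phenol are occupied.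
- Where it is equal or better: in convergence and step count it is the better plan.
- Against it: the absolute configuration would have to come from a chiral catalyst acting on a hindered, fully substituted heterodiene; the remote acyl stereocentre gives no help. The regiochemistry needs the aryl group, not the acetoxy group, to control the polarisation of A8. A8 must be geometrically pure and must not isomerise under the acid that generates A7. A7 can dimerise.
- Comparison: structurally it makes two ring bonds and two stereocentres at once, where the chosen key step makes two bonds and no stereocentre. Mechanistically its facial selectivity is the weak point, whereas the chosen plan sets C3 with an auxiliary and C2 by chelation, both with predictable models. It is shorter, but any shortfall in selectivity would appear late as stereoisomer mixtures.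

Key step: step 10

Remark on the chemistry: the auxiliary is taken as the (S)-4-benzyl oxazolidinone, the enantiomer that gives the (R) ether carbon; the ring-A C–H between the two benzyloxy groups is also acidic, so the amide base in the key step is limited to a small excess.

## Route

Step 1
Reactants: 1 5-bromoresorcinol
Product: 2 1,3-bis(benzyloxy)-5-bromobenzene
Conditions: BnBr (2.2 equiv), K2CO3, DMF, 60 °C
Reagents that add atoms: benzyl bromide, BrCc1ccccc1
Why: Williamson ether synthesis on both phenols; the aryl bromide is inert to carbonate and to benzyl bromide.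

Step 2
Reactants: 2 1,3-bis(benzyloxy)-5-bromobenzene
Product: 4 2,4-bis(benzyloxy)-6-bromobenzaldehyde, via iminium chloride 3 (not isolated)
Conditions: POCl3, DMF, 0 → 70 °C; then aq NaOAc
Reagents that add atoms: N,N-dimethylformamide, CN(C)C=O; water, O
Why: Vilsmeier–Haack formylation; attack next to bromine (para to one benzyloxy group, ortho to the other) should be preferred over the more hindered carbon between the two ethers, as is general for 1-bromo-3,5-dialkoxybenzenes, and hydrolysis of 3 frees the aldehyde.

Step 3
Reactants: 4 2,4-bis(benzyloxy)-6-bromobenzaldehyde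
Product: 5 [2,4-bis(benzyloxy)-6-bromophenyl]methanol
Conditions: NaBH4, THF/MeOH, 0 °C
Reagents that add atoms: none
Why: Borohydride reduction of an aryl aldehyde; aryl bromide and benzyl ethers are untouched.

Step 4
Reactants: 5 [2,4-bis(benzyloxy)-6-bromophenyl]methanol
Product: 6 1,5-bis(benzyloxy)-3-bromo-2-(bromomethyl)benzene
Conditions: PBr3 (0.4 equiv), CH2Cl2, 0 °C; used at once without chromatography
Reagents that add atoms: phosphorus tribromide, BrP(Br)Br
Why: Conversion of an activated benzylic alcohol into the bromide; the product is an electron-rich benzylic halide and should be kept cold and used immediately.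

Step 5
Reactants: 7 (S)-4-benzyloxazolidin-2-one; 8 (benzyloxy)acetyl chloride
Product: 10 (4S)-4-benzyl-3-[(benzyloxy)acetyl]oxazolidin-2-one, via N-lithio oxazolidinone 9 (not isolated)
Conditions: n-BuLi, THF, −78 °C; then 8, −78 → 0 °C
Reagents that add atoms: none
Why: N-acylation of the lithiated Evans auxiliary with an acid chloride, the standard entry to glycolate imides.

Step 6
Reactants: 10 (4S)-4-benzyl-3-[(benzyloxy)acetyl]oxazolidin-2-one; 6 1,5-bis(benzyloxy)-3-bromo-2-(bromomethyl)benzene
Product: 12 (4S)-4-benzyl-3-[(2R)-2-(benzyloxy)-3-[2,4-bis(benzyloxy)-6-bromophenyl]propanoyl]oxazolidin-2-one, via sodium Z-enolate 11 (not isolated)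
Conditions: NaN(SiMe3)2, THF, −78 °C; then 6, −78 → −45 °C
Reagents that add atoms: none
Why: Evans asymmetric alkylation of a glycolate imide; the sodium-chelated Z-enolate is alkylated on the face opposite the C4 benzyl group of the (S)-auxiliary, which sets the ether-bearing carbon (future C3) as R, and the benzylic bromide is reactive enough for the cold enolate.

Step 7
Reactants: 12 (4S)-4-benzyl-3-[(2R)-2-(benzyloxy)-3-[2,4-bis(benzyloxy)-6-bromophenyl]propanoyl]oxazolidin-2-one
Product: 13 (2R)-2-(benzyloxy)-3-[2,4-bis(benzyloxy)-6-bromophenyl]propan-1-ol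
Conditions: LiBH4, MeOH (1 equiv), THF, 0 °C
Reagents that add atoms: none
Why: Reductive cleavage of the N-acyl oxazolidinone to the primary alcohol with recovery of the auxiliary; the stereocentre, the aryl bromide and the ethers are not affected.

Step 8
Reactants: 13 (2R)-2-(benzyloxy)-3-[2,4-bis(benzyloxy)-6-bromophenyl]propan-1-ol
Product: 14 (2R)-2-(benzyloxy)-3-[2,4-bis(benzyloxy)-6-bromophenyl]propanal
Conditions: Dess–Martin periodinane, NaHCO3, CH2Cl2, 0 °C → rt; used directly
Reagents that add atoms: none
Why: Dess–Martin oxidation under buffered, non-basic conditions, chosen because α-alkoxy aldehydes epimerise easily; the crude aldehyde is taken on at once.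

Step 9
Reactants: 15 4-bromo-1,2-bis(benzyloxy)benzene; 14 (2R)-2-(benzyloxy)-3-[2,4-bis(benzyloxy)-6-bromophenyl]propanal
Product: 17 (1R,2R)-2-(benzyloxy)-1-[3,4-bis(benzyloxy)phenyl]-3-[2,4-bis(benzyloxy)-6-bromophenyl]propan-1-ol, via aryl Grignard reagent 16 (not isolated)
Conditions: 15, Mg, THF, rt → 50 °C; then added to 14 precomplexed with MgBr2·OEt2, CH2Cl2, −78 °C
Reagents that add atoms: none
Why: Chelation-controlled Grignard addition (Cram chelate model); magnesium bridges the aldehyde and benzyloxy oxygens and the aryl group enters from the side away from the benzylic substituent, which should give the threo carbinol with the new centre (future C2) as R; the aryl bromide of 14 does not exchange with an aryl Grignard reagent at −78 °C.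

Step 10
Reactants: 17 (1R,2R)-2-(benzyloxy)-1-[3,4-bis(benzyloxy)phenyl]-3-[2,4-bis(benzyloxy)-6-bromophenyl]propan-1-ol
Product: 22 (2R,3R)-3,5,7-tris(benzyloxy)-2-[3,4-bis(benzyloxy)phenyl]chromane-8-carbaldehyde, via dilithio bromoarene 18 (not isolated), via aryne alkoxide 19 (not isolated), via 8-lithioflavan 20 (not isolated), via lithium hemiaminolate 21 (not isolated)
Conditions: LiTMP (lithium 2,2,6,6-tetramethylpiperidide, from the amine and n-BuLi; 2.3 equiv), THF, −78 → −30 °C; then DMF (5 equiv), −78 °C → rt; aq NH4Cl
Reagents that add atoms: N,N-dimethylformamide, CN(C)C=O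
Why: LiTMP removes the hydroxyl proton and then the ring proton flanked by bromine and a benzyloxy group (18); on warming LiBr is lost and the aryne 19 spans the future C8–C8a bond. The tethered lithium alkoxide adds to the nearer aryne carbon (future C8a) in a 6-exo-dig closure of ring C and leaves the carbanion on C8 (20), where it is flanked by two oxygens; DMF formylates it through 21, which collapses to the aldehyde on work-up. The closest known reaction types are base-induced benzyne ring closures by tethered alkoxide or amide nucleophiles, anionic aryne cyclisations whose aryllithium products are quenched with electrophiles, and the formylation of 2,6-dialkoxyaryllithiums with DMF; telescoping them on an alkoxide tether is the untested element. No stereocentre is created: the carbinol C–O bond is never broken, so the (1R,2R) threo alcohol should give the (2R,3R) cis flavan with retention. Site selectivity of metalation is needed: bromine acidifies the adjacent C–H more than a second ether does, only that anion can expel bromide, lithiation between the two benzyloxy groups is reversible through the free amine, and the small excess of base should keep that position unmetalated when DMF is added. Regiochemistry of the addition is secured twice, by the tether length and by the inductive preference for an anion ortho to the benzyloxy group. Ring size is secured by the benzyl ether on the neighbouring oxygen, which leaves the carbinol oxygen as the only internal nucleophile, and LiTMP is too hindered to add to the aryne at a competitive rate.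

Step 11
Reactants: 22 (2R,3R)-3,5,7-tris(benzyloxy)-2-[3,4-bis(benzyloxy)phenyl]chromane-8-carbaldehyde
Product: 23 [(2R,3R)-3,5,7-tris(benzyloxy)-2-[3,4-bis(benzyloxy)phenyl]chroman-8-yl]methanol
Conditions: NaBH4, THF/MeOH, 0 °C → rt
Reagents that add atoms: none
Why: Borohydride reduction of a hindered, electron-rich aryl aldehyde to the benzylic alcohol; nothing else in the molecule is reducible under these conditions.

Step 12
Reactants: 24 (S)-2-methylbutanoic acid; 25 2-methylphloroglucinol
Product: 27 (2S)-2-methyl-1-(2,4,6-trihydroxy-3-methylphenyl)butan-1-one, via acid chloride 26 (not isolated)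
Conditions: (COCl)2, DMF (cat.), CH2Cl2, 0 °C → rt, evaporate; then 25, AlCl3, CH2Cl2/PhNO2, 0 °C → rt
Reagents that add atoms: none
Why: Friedel–Crafts acylation; the two open ring carbons of 25 are equivalent, so only one C-acyl product is possible, and the base-free formation of 26 and the low temperature should preserve the α-stereocentre.

Step 13
Reactants: 27 (2S)-2-methyl-1-(2,4,6-trihydroxy-3-methylphenyl)butan-1-one
Product: 28 (2S)-1-[4,6-bis(benzyloxy)-2-hydroxy-3-methylphenyl]-2-methylbutan-1-one
Conditions: BnBr (2.05 equiv), K2CO3, acetone, rt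
Reagents that add atoms: benzyl bromide, BrCc1ccccc1
Why: Partial Williamson etherification; the hydroxyl para to the ketone is the most acidic, and of the two chelated ortho hydroxyls the one next to ring hydrogen is the less hindered, so the hydroxyl wedged between the C-methyl and acyl groups should remain, as is usual in the partial alkylation of C-methylated acylphloroglucinols.

Step 14
Reactants: 28 (2S)-1-[4,6-bis(benzyloxy)-2-hydroxy-3-methylphenyl]-2-methylbutan-1-one
Product: 29 (2S)-1-[4,6-bis(benzyloxy)-2-methoxy-3-methylphenyl]-2-methylbutan-1-one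
Conditions: MeI (excess), K2CO3, DMF, 40 °C
Reagents that add atoms: iodomethane, CI
Why: O-methylation of the last, hydrogen-bonded phenol; carbonate is too weak a base to enolise the twisted aryl ketone, so the α-stereocentre should hold.

Step 15
Reactants: 29 (2S)-1-[4,6-bis(benzyloxy)-2-methoxy-3-methylphenyl]-2-methylbutan-1-one
Product: 30 (2S)-1-(4,6-dihydroxy-2-methoxy-3-methylphenyl)-2-methylbutan-1-one
Conditions: H2 (1 atm), Pd/C, EtOAc, rt
Reagents that add atoms: none
Why: Hydrogenolysis of the two benzyl ethers; the hindered, chelated acylphloroglucinol ketone is not reduced under these conditions.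

Step 16
Reactants: 23 [(2R,3R)-3,5,7-tris(benzyloxy)-2-[3,4-bis(benzyloxy)phenyl]chroman-8-yl]methanol; 30 (2S)-1-(4,6-dihydroxy-2-methoxy-3-methylphenyl)-2-methylbutan-1-one
Product: 32 (2S)-1-{3-[((2R,3R)-3,5,7-tris(benzyloxy)-2-[3,4-bis(benzyloxy)phenyl]chroman-8-yl)methyl]-2,4-dihydroxy-6-methoxy-5-methylphenyl}-2-methylbutan-1-one, via benzylic cation 31 (not isolated)
Conditions: 30 (2.5 equiv), p-toluenesulfonic acid monohydrate (10 mol %), CH2Cl2/MeCN, −20 → 0 °C, slow addition of 23
Reagents that add atoms: none
Why: Friedel–Crafts alkylation; the alcohol ionises under weak acid because three ring-A oxygens stabilise 31, and the free acylphloroglucinol attacks with its single open carbon between two hydroxyls. The excess of 30 and the slow addition are meant to suppress attack by C6 of a second flavan, and the mild acid should leave ring C closed.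

Step 17
Reactants: 32 (2S)-1-{3-[((2R,3R)-3,5,7-tris(benzyloxy)-2-[3,4-bis(benzyloxy)phenyl]chroman-8-yl)methyl]-2,4-dihydroxy-6-methoxy-5-methylphenyl}-2-methylbutan-1-one
Product: 33 (2S)-1-{3-[((2R,3R)-2-(3,4-dihydroxyphenyl)-3,5,7-trihydroxychroman-8-yl)methyl]-2,4-dihydroxy-6-methoxy-5-methylphenyl}-2-methylbutan-1-one (the target)
Conditions: H2 (1 atm), Pd(OH)2/C, THF/MeOH, rt
Reagents that add atoms: none
Why: Global hydrogenolysis of five benzyl ethers under neutral conditions, which do not epimerise C2; the chelated aryl ketone, the diarylmethane and the cyclic benzylic ether are expected to survive at atmospheric pressure if the reaction is stopped on completion.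

## Compound list

1 | 5-bromoresorcinol | Oc1cc(O)cc(Br)c1 | starting material
2 | 1,3-bis(benzyloxy)-5-bromobenzene | Brc1cc(OCc2ccccc2)cc(OCc2ccccc2)c1 | intermediate
3 | [2,4-bis(benzyloxy)-6-bromobenzylidene]dimethyliminium chloride (not isolated) | C[N+](C)=Cc1c(Br)cc(OCc2ccccc2)cc1OCc1ccccc1.[Cl-] | intermediate
4 | 2,4-bis(benzyloxy)-6-bromobenzaldehyde | O=Cc1c(Br)cc(OCc2ccccc2)cc1OCc1ccccc1 | intermediate
5 | [2,4-bis(benzyloxy)-6-bromophenyl]methanol | OCc1c(Br)cc(OCc2ccccc2)cc1OCc1ccccc1 | intermediate
6 | 1,5-bis(benzyloxy)-3-bromo-2-(bromomethyl)benzene | BrCc1c(Br)cc(OCc2ccccc2)cc1OCc1ccccc1 | intermediate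
7 | (S)-4-benzyloxazolidin-2-one | O=C1N[C@@H](Cc2ccccc2)CO1 | starting material
8 | (benzyloxy)acetyl chloride | O=C(Cl)COCc1ccccc1 | starting material
9 | lithium salt of (S)-4-benzyloxazolidin-2-one (not isolated) | [Li]N1[C@@H](Cc2ccccc2)COC1=O | intermediate
10 | (4S)-4-benzyl-3-[(benzyloxy)acetyl]oxazolidin-2-one | O=C(COCc1ccccc1)N1[C@@H](Cc2ccccc2)COC1=O | intermediate
11 | sodium (Z)-enolate of 10 (not isolated) | [Na+].[O-]\C(=C/OCc1ccccc1)N1[C@@H](Cc2ccccc2)COC1=O | intermediate
12 | (4S)-4-benzyl-3-[(2R)-2-(benzyloxy)-3-[2,4-bis(benzyloxy)-6-bromophenyl]propanoyl]oxazolidin-2-one | O=C([C@H](OCc1ccccc1)Cc1c(Br)cc(OCc2ccccc2)cc1OCc1ccccc1)N1[C@@H](Cc2ccccc2)COC1=O | intermediate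
13 | (2R)-2-(benzyloxy)-3-[2,4-bis(benzyloxy)-6-bromophenyl]propan-1-ol | OC[C@H](OCc1ccccc1)Cc1c(Br)cc(OCc2ccccc2)cc1OCc1ccccc1 | intermediate
14 | (2R)-2-(benzyloxy)-3-[2,4-bis(benzyloxy)-6-bromophenyl]propanal | O=C[C@H](OCc1ccccc1)Cc1c(Br)cc(OCc2ccccc2)cc1OCc1ccccc1 | intermediate
15 | 4-bromo-1,2-bis(benzyloxy)benzene | Brc1ccc(OCc2ccccc2)c(OCc2ccccc2)c1 | starting material
16 | [3,4-bis(benzyloxy)phenyl]magnesium bromide (not isolated) | Br[Mg]c1ccc(OCc2ccccc2)c(OCc2ccccc2)c1 | intermediate
17 | (1R,2R)-2-(benzyloxy)-1-[3,4-bis(benzyloxy)phenyl]-3-[2,4-bis(benzyloxy)-6-bromophenyl]propan-1-ol | O[C@H](c1ccc(OCc2ccccc2)c(OCc2ccccc2)c1)[C@H](OCc1ccccc1)Cc1c(Br)cc(OCc2ccccc2)cc1OCc1ccccc1 | intermediate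
18 | lithium alkoxide of 17 lithiated on the ring carbon between bromine and benzyloxy (not isolated) | [Li]O[C@H](c1ccc(OCc2ccccc2)c(OCc2ccccc2)c1)[C@H](OCc1ccccc1)Cc1c(Br)c([Li])c(OCc2ccccc2)cc1OCc1ccccc1 | intermediate
19 | aryne (across the future C8–C8a bond) as its lithium alkoxide (not isolated) | [Li]O[C@H](c1ccc(OCc2ccccc2)c(OCc2ccccc2)c1)[C@H](OCc1ccccc1)CC1=C(OCc2ccccc2)C=C(OCc2ccccc2)C#C1 | intermediate
20 | (2R,3R)-3,5,7-tris(benzyloxy)-2-[3,4-bis(benzyloxy)phenyl]chroman-8-yllithium (not isolated) | [Li]c1c(OCc2ccccc2)cc(OCc2ccccc2)c2c1O[C@H](c1ccc(OCc3ccccc3)c(OCc3ccccc3)c1)[C@H](OCc1ccccc1)C2 | intermediate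
21 | lithium hemiaminolate from 20 and DMF, both epimers at the new carbon (not isolated) | CN(C)C(O[Li])c1c(OCc2ccccc2)cc(OCc2ccccc2)c2c1O[C@H](c1ccc(OCc3ccccc3)c(OCc3ccccc3)c1)[C@H](OCc1ccccc1)C2 | intermediate
22 | (2R,3R)-3,5,7-tris(benzyloxy)-2-[3,4-bis(benzyloxy)phenyl]chromane-8-carbaldehyde (8-formyl-penta-O-benzyl-(−)-epicatechin) | O=Cc1c(OCc2ccccc2)cc(OCc2ccccc2)c2c1O[C@H](c1ccc(OCc3ccccc3)c(OCc3ccccc3)c1)[C@H](OCc1ccccc1)C2 | intermediate
23 | [(2R,3R)-3,5,7-tris(benzyloxy)-2-[3,4-bis(benzyloxy)phenyl]chroman-8-yl]methanol | OCc1c(OCc2ccccc2)cc(OCc2ccccc2)c2c1O[C@H](c1ccc(OCc3ccccc3)c(OCc3ccccc3)c1)[C@H](OCc1ccccc1)C2 | intermediate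
24 | (S)-2-methylbutanoic acid | CC[C@H](C)C(=O)O | starting material
25 | 2-methylphloroglucinol | Cc1c(O)cc(O)cc1O | starting material
26 | (S)-2-methylbutanoyl chloride (not isolated) | CC[C@H](C)C(=O)Cl | intermediate
27 | (2S)-2-methyl-1-(2,4,6-trihydroxy-3-methylphenyl)butan-1-one | CC[C@H](C)C(=O)c1c(O)cc(O)c(C)c1O | intermediate
28 | (2S)-1-[4,6-bis(benzyloxy)-2-hydroxy-3-methylphenyl]-2-methylbutan-1-one | CC[C@H](C)C(=O)c1c(OCc2ccccc2)cc(OCc2ccccc2)c(C)c1O | intermediate
29 | (2S)-1-[4,6-bis(benzyloxy)-2-methoxy-3-methylphenyl]-2-methylbutan-1-one | CC[C@H](C)C(=O)c1c(OCc2ccccc2)cc(OCc2ccccc2)c(C)c1OC | intermediate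
30 | (2S)-1-(4,6-dihydroxy-2-methoxy-3-methylphenyl)-2-methylbutan-1-one | CC[C@H](C)C(=O)c1c(O)cc(O)c(C)c1OC | intermediate
31 | [(2R,3R)-3,5,7-tris(benzyloxy)-2-[3,4-bis(benzyloxy)phenyl]chroman-8-yl]methylium (not isolated) | [CH2+]c1c(OCc2ccccc2)cc(OCc2ccccc2)c2c1O[C@H](c1ccc(OCc3ccccc3)c(OCc3ccccc3)c1)[C@H](OCc1ccccc1)C2 | intermediate
32 | (2S)-1-{3-[((2R,3R)-3,5,7-tris(benzyloxy)-2-[3,4-bis(benzyloxy)phenyl]chroman-8-yl)methyl]-2,4-dihydroxy-6-methoxy-5-methylphenyl}-2-methylbutan-1-one | CC[C@H](C)C(=O)c1c(O)c(Cc2c(OCc3ccccc3)cc(OCc3ccccc3)c3c2O[C@H](c2ccc(OCc4ccccc4)c(OCc4ccccc4)c2)[C@H](OCc2ccccc2)C3)c(O)c(C)c1OC | intermediate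
33 | (2S)-1-{3-[((2R,3R)-2-(3,4-dihydroxyphenyl)-3,5,7-trihydroxychroman-8-yl)methyl]-2,4-dihydroxy-6-methoxy-5-methylphenyl}-2-methylbutan-1-one | CC[C@H](C)C(=O)c1c(O)c(Cc2c(O)cc(O)c3c2O[C@H](c2ccc(O)c(O)c2)[C@H](O)C3)c(O)c(C)c1OC | target

## Step count and least certain steps

Total: 17 steps. Longest linear sequence: 12 steps from 1 (steps 1–4, 6–11, 16, 17). Side branches: one step to 10 (step 5) and four steps to 30 (steps 12–15).

**Step 10 (key step).**
- What may go wrong: metalation at the ring carbon between the two benzyloxy groups instead of next to bromine; proton transfer to the C8 aryllithium before the formamide arrives; addition of the hindered amide to the aryne; base-induced rearrangement of aryl benzyl ethers at the temperature needed for loss of LiBr.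
- Fallback: it sets out from 17 and comes back at 22, forming the two bonds in separate, known operations. Intramolecular Buchwald–Hartwig etherification (Pd(OAc)2, 2-(di-tert-butylphosphino)-1,1'-binaphthyl, Cs2CO3, toluene, 80 °C) closes ring C to penta-O-benzyl-(−)-epicatechin F1. Electrophilic bromination with N-bromosuccinimide in CH2Cl2 at low temperature, which on 5,7-di-O-alkyl flavan-3-ols is expected at C8, gives the 8-bromo derivative F2. Bromine–lithium exchange with n-BuLi in THF at −78 °C followed by DMF returns 22.

**Step 16.**
- What may go wrong: alkylation of C6 of a second flavan molecule by the cation (oligomerisation); acid-induced opening of ring C with loss of the C2 configuration; O-alkylation of ring D instead of C-alkylation.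
- Fallback: it sets out from 22 and 30 and comes back at 32, bypassing 23 and all acid. It is a reductive alkylation: L-proline-catalysed Knoevenagel condensation of the aldehyde with the acylphloroglucinol gives the quinone methide F3 (not isolated), which is reduced in the same flask by diethyl 2,6-dimethyl-1,4-dihydropyridine-3,5-dicarboxylate (Hantzsch ester) in CH2Cl2/EtOH.

**Step 13.**
- What may go wrong: insufficient discrimination between the two hydroxyls ortho to the ketone, so that benzylation also occurs on the oxygen that must later be methylated.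
- Fallback: it sets out from 26 and comes back at 30, with the C-methyl group introduced last so that no such selectivity is needed. Acylation of phloroglucinol with 26 (AlCl3) gives (2S)-2-methyl-1-(2,4,6-trihydroxyphenyl)butan-1-one F4. Benzylation with two equivalents of BnBr and K2CO3 can only give (2S)-1-[2,4-bis(benzyloxy)-6-hydroxyphenyl]-2-methylbutan-1-one F5, because the two ortho hydroxyls are equivalent. Magnesium-mediated ortho-formylation (MgCl2, Et3N, paraformaldehyde; Casnati–Skattebøl) can only occur at the one free position ortho to the phenol and gives 4,6-bis(benzyloxy)-2-hydroxy-3-[(2S)-2-methylbutanoyl]benzaldehyde F6. Methylation (MeI, K2CO3) gives 4,6-bis(benzyloxy)-2-methoxy-3-[(2S)-2-methylbutanoyl]benzaldehyde F7. Hydrogenation (H2, Pd/C, EtOAc/AcOH) removes both benzyl groups and takes the electron-rich aldehyde down to the methyl group, giving 30.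

**Step 9.**
- What may go wrong: poor facial selectivity if non-chelated addition competes (THF from the Grignard solution weakens the chelate); enolisation and epimerisation of the α-alkoxy aldehyde.
- Fallback: it sets out from 12 and comes back at 17, with reagent control in place of chelation. Transamidation of 12 with MeONHMe·HCl and AlMe3 gives the Weinreb amide (2R)-2-(benzyloxy)-3-[2,4-bis(benzyloxy)-6-bromophenyl]-N-methoxy-N-methylpropanamide F8. Addition of 16 gives the ketone (2R)-2-(benzyloxy)-1-[3,4-bis(benzyloxy)phenyl]-3-[2,4-bis(benzyloxy)-6-bromophenyl]propan-1-one F9. Corey–Bakshi–Shibata reduction with the (R)-methyl oxazaborolidine [(R)-1-methyl-3,3-diphenyltetrahydro-1H,3H-pyrrolo[1,2-c][1,3,2]oxazaborole] and BH3·SMe2, with the aryl group as the large substituent, should deliver the (1R) carbinol 17.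

**Step 6.**
- What may go wrong: self-alkylation or hydrolysis of the electron-rich benzylic bromide before it meets the enolate; slow alkylation because both ortho positions of the electrophile are substituted; thermal breakdown of the glycolate enolate if the mixture has to be warmed.
- Fallback: it sets out from 4 and comes back at 13, replacing the alkylation by an aldol addition and a deoxygenation. The imide of the opposite auxiliary, (4R)-4-benzyl-3-[(benzyloxy)acetyl]oxazolidin-2-one F10, is made from commercial (R)-4-benzyloxazolidin-2-one and 8 as in step 5. Its boron enolate (Bu2BOTf, i-Pr2NEt, CH2Cl2) adds to 4 in an Evans syn aldol to give (4R)-4-benzyl-3-[(2R,3S)-2-(benzyloxy)-3-[2,4-bis(benzyloxy)-6-bromophenyl]-3-hydroxypropanoyl]oxazolidin-2-one F11. Ionic hydrogenation of the activated benzylic alcohol (Et3SiH, CF3CO2H, CH2Cl2, −20 °C) gives (4R)-4-benzyl-3-[(2R)-2-(benzyloxy)-3-[2,4-bis(benzyloxy)-6-bromophenyl]propanoyl]oxazolidin-2-one F12. LiBH4 reduction gives 13.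

## Further compounds

F1 | step 10 | (2R,3R)-3,5,7-tris(benzyloxy)-2-[3,4-bis(benzyloxy)phenyl]chromane (penta-O-benzyl-(−)-epicatechin) | c1(OCc2ccccc2)cc(OCc2ccccc2)c2c(c1)O[C@H](c1ccc(OCc3ccccc3)c(OCc3ccccc3)c1)[C@H](OCc1ccccc1)C2
F2 | step 10 | (2R,3R)-3,5,7-tris(benzyloxy)-2-[3,4-bis(benzyloxy)phenyl]-8-bromochromane | Brc1c(OCc2ccccc2)cc(OCc2ccccc2)c2c1O[C@H](c1ccc(OCc3ccccc3)c(OCc3ccccc3)c1)[C@H](OCc1ccccc1)C2
F3 | step 16 | quinone methide from 22 and 30 (exocyclic alkene geometry not defined, not isolated) | CC[C@H](C)C(=O)C1=C(O)C(=Cc2c(OCc3ccccc3)cc(OCc3ccccc3)c3c2O[C@H](c2ccc(OCc4ccccc4)c(OCc4ccccc4)c2)[C@H](OCc2ccccc2)C3)C(=O)C(C)=C1OC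
F4 | step 13 | (2S)-2-methyl-1-(2,4,6-trihydroxyphenyl)butan-1-one | CC[C@H](C)C(=O)c1c(O)cc(O)cc1O
F5 | step 13 | (2S)-1-[2,4-bis(benzyloxy)-6-hydroxyphenyl]-2-methylbutan-1-one | CC[C@H](C)C(=O)c1c(OCc2ccccc2)cc(OCc2ccccc2)cc1O
F6 | step 13 | 4,6-bis(benzyloxy)-2-hydroxy-3-[(2S)-2-methylbutanoyl]benzaldehyde | CC[C@H](C)C(=O)c1c(OCc2ccccc2)cc(OCc2ccccc2)c(C=O)c1O
F7 | step 13 | 4,6-bis(benzyloxy)-2-methoxy-3-[(2S)-2-methylbutanoyl]benzaldehyde | CC[C@H](C)C(=O)c1c(OCc2ccccc2)cc(OCc2ccccc2)c(C=O)c1OC
F8 | step 9 | (2R)-2-(benzyloxy)-3-[2,4-bis(benzyloxy)-6-bromophenyl]-N-methoxy-N-methylpropanamide | CON(C)C(=O)[C@H](OCc1ccccc1)Cc1c(Br)cc(OCc2ccccc2)cc1OCc1ccccc1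
F9 | step 9 | (2R)-2-(benzyloxy)-1-[3,4-bis(benzyloxy)phenyl]-3-[2,4-bis(benzyloxy)-6-bromophenyl]propan-1-one | O=C(c1ccc(OCc2ccccc2)c(OCc2ccccc2)c1)[C@H](OCc1ccccc1)Cc1c(Br)cc(OCc2ccccc2)cc1OCc1ccccc1
F10 | step 6 | (4R)-4-benzyl-3-[(benzyloxy)acetyl]oxazolidin-2-one | O=C(COCc1ccccc1)N1[C@H](Cc2ccccc2)COC1=O
F11 | step 6 | (4R)-4-benzyl-3-[(2R,3S)-2-(benzyloxy)-3-[2,4-bis(benzyloxy)-6-bromophenyl]-3-hydroxypropanoyl]oxazolidin-2-one | O=C([C@H](OCc1ccccc1)[C@@H](O)c1c(Br)cc(OCc2ccccc2)cc1OCc1ccccc1)N1[C@H](Cc2ccccc2)COC1=O
F12 | step 6 | (4R)-4-benzyl-3-[(2R)-2-(benzyloxy)-3-[2,4-bis(benzyloxy)-6-bromophenyl]propanoyl]oxazolidin-2-one | O=C([C@H](OCc1ccccc1)Cc1c(Br)cc(OCc2ccccc2)cc1OCc1ccccc1)N1[C@H](Cc2ccccc2)COC1=O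
A1 | alternative 1 | aryl ether of the bridged ring-A phenol with (R)-[(R)-oxiran-2-yl][3,4-bis(pivaloyloxy)phenyl]methanol, rings A and D as four benzyl ethers | CC[C@H](C)C(=O)c1c(OCc2ccccc2)c(Cc2c(OCc3ccccc3)cc(OCc3ccccc3)cc2O[C@H](c2ccc(OC(=O)C(C)(C)C)c(OC(=O)C(C)(C)C)c2)[C@H]2CO2)c(OCc2ccccc2)c(C)c1OC
A2 | alternative 1 | (2R,3R) flavan-3-ol with ring B as bis-pivalate and four benzyl ethers | CC[C@H](C)C(=O)c1c(OCc2ccccc2)c(Cc2c(OCc3ccccc3)cc(OCc3ccccc3)c3c2O[C@H](c2ccc(OC(=O)C(C)(C)C)c(OC(=O)C(C)(C)C)c2)[C@H](O)C3)c(OCc2ccccc2)c(C)c1OC
A3 | alternative 2 | 3-methoxy-4-methylcyclobut-2-en-1-one | COC1=CC(=O)C1C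
A4 | alternative 2 | 8-[3-(triisopropylsilyloxy)prop-2-yn-1-yl]-penta-O-benzyl-(−)-epicatechin | CC(C)[Si](C(C)C)(C(C)C)OC#CCc1c(OCc2ccccc2)cc(OCc2ccccc2)c2c1O[C@H](c1ccc(OCc3ccccc3)c(OCc3ccccc3)c1)[C@H](OCc1ccccc1)C2
A5 | alternative 2 | ring-D phenol lacking the acyl group (OH, bridge, OTIPS, H, OCH3, CH3 in order) on penta-O-benzyl-(−)-epicatechin | COc1cc(O[Si](C(C)C)(C(C)C)C(C)C)c(Cc2c(OCc3ccccc3)cc(OCc3ccccc3)c3c2O[C@H](c2ccc(OCc4ccccc4)c(OCc4ccccc4)c2)[C@H](OCc2ccccc2)C3)c(O)c1C
A6 | alternative 3 | ring-A salicyl alcohol carrying the benzyl-protected ring D on the bridge | CC[C@H](C)C(=O)c1c(OCc2ccccc2)c(Cc2c(OCc3ccccc3)cc(OCc3ccccc3)c(CO)c2O)c(OCc2ccccc2)c(C)c1OC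
A7 | alternative 3 | ortho-quinone methide from A6 (C4 as exocyclic methylene, C8a oxygen as carbonyl) | CC[C@H](C)C(=O)c1c(OCc2ccccc2)c(CC2=C(OCc3ccccc3)C=C(OCc3ccccc3)C(=C)C2=O)c(OCc2ccccc2)c(C)c1OC
A8 | alternative 3 | (Z)-2-[3,4-bis(benzyloxy)phenyl]ethenyl acetate | CC(=O)O/C=C\c1ccc(OCc2ccccc2)c(OCc2ccccc2)c1
A9 | alternative 3 | hexa-O-benzyl target as its (2R,3R) C3 acetate | CC[C@H](C)C(=O)c1c(OCc2ccccc2)c(Cc2c(OCc3ccccc3)cc(OCc3ccccc3)c3c2O[C@H](c2ccc(OCc4ccccc4)c(OCc4ccccc4)c2)[C@H](OC(C)=O)C3)c(OCc2ccccc2)c(C)c1OC
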